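A small charge shows the pattern, and 1 M of starting material under gas phase held at 200 mM is the elm run; the oak run holds 1.5 M.

all flasks: gas phase 200 mM (held)

| charge | starting material | remark | time |
|---|---|---|---|
| elm | 1 M | run made earlier |  |
| oak | 1.5 M | run made earlier |  |
| flask | 2.0 M |  | 20 min |

| run | time / min | target / % | starting material / % |
|---|---|---|---|
| elm | 1.50 | 1.6 | 98.0 |
| elm | 3.00 | 4.2 | 95.9 |
| elm | 5.00 | 7.1 | 92.9 |
| elm | 6.00 | 8.9 | 90.9 |
| elm | 8.00 | 11.2 | 88.3 |
| elm | 10.0 | 14.3 | 85.3 |
| elm | 12.0 | 16.6 | 82.8 |
| oak | 1.50 | 1.3 | 98.2 |
| oak | 3.00 | 3.4 | 96.2 |
| oak | 5.00 | 6.8 | 93.0 |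
| oak | 6.00 | 8.5 | 91.5 |
| oak | 8.00 | 11.2 | 89.3 |
| oak | 10.0 | 13.1 | 86.0 |
| oak | 12.0 | 16.1 | 83.0 |

(each reading ± 0.3 percentage points)

- at the start none of the gas phase is in solution

* the target standing at 20 min, as a percentage of the starting material charged
* concentration of dissolved gas in solution at 20 min, in percent of saturation

At the start the elm run has no gas in solution. At 1.50 min it holds 1.6% of target, less than the 2.08% that its average pace up to its last reading gives. In the middle the elm run keeps a steady pace. At 12.0 min the starting material stands at 82.8% in the elm run and 83.0% in the oak run, which is a loss of 0.0157 min⁻¹ and 0.0155 min⁻¹. A larger charge therefore loses about the same share each minute, the pseudo-first-order pattern. That share of the starting material present, lost per minute, is the fractional loss 0.0156 min⁻¹, and integrating it gives the amount left as exp(−fractional loss × time).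

At the end of the 2.0 M flask, 20 min leaves 73.2% of the starting material, so the reckoning here gives 26.8% of target. That figure counts all lost starting material as target, and at its last reading the elm run falls 0.6 percentage points short of its charge, against a scatter of 0.3 points on each reading. The readings show no level of dissolved gas, so no saturation figure is reckoned here.

The forecast gives 26.3% of target, a little below this reckoning, and 95% of saturation, holding that “the liquid stays near saturation and transfer is not yet limiting”.

The flask gives 24.6% of target and 82.7% of saturation, with 74% of the starting material left against the reckoned 73.2%.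

    starting material + dissolved gas → target (k = 0.0960 M⁻¹ min⁻¹)
    gas phase ⇌ dissolved gas, rate k2*(csat - [dissolved gas]) (kL = 1.40 min⁻¹)
    starting material → decomposition product (k = 2.70 × 10⁻⁵ min⁻¹)
    dissolved gas + target → over-reacted product (k = 0.0420 M⁻¹ min⁻¹)
    dissolved gas → decomposed reagent (k = 0.130 min⁻¹)

The forecast stands 12 points above the flask on saturation. In the flask, transfer alone closes the gap to saturation with a half-life of 0.495 min, shorter than the 3.6 min of dissolved gas going into target at the charged amount or the 5.3 min going into decomposed reagent, and at 20.0 min dissolved gas is made as fast as it is used (a ratio of 1.00) at 0.165 M. For the same flask read at 80 min, the fractional loss of 0.0156 min⁻¹ leaves 28.7% of the starting material; the computed run has 28%.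

The numbers in the tables are calculated for substances that don't exist, and the scatter is random.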